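## Retrosynthetic overview

1. The target is cut last at the CH2 bridge: a Mannich-type (carba-Betti) union of the 6-acetyl-(3R)-chroman-3-ol, whose only free aromatic carbon is C8, with 6-ethyl-4-hydroxy-5-methyl-2-pyranone and Me2N=CH2+.
2. The chromanol is cut to twofold-symmetric 2,4,6-trihydroxyacetophenone and (R)-3,3-dimethylglycidyl tosylate in a one-flask annulation: ring-carbon alkylation (C4–C4a), then acid 6-endo epoxide opening by the para-OH (O1–C2). The carbinol stereocentre is carried in with the epoxide.
3. The (R)-epoxy tosylate comes from prenol by Sharpless asymmetric epoxidation with D-(−)-tartrate and in situ tosylation.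
4. The pyranone comes from methyl 4-methyl-3,5-dioxoheptanoate, made from the dianion of methyl 3-oxopentanoate and methyl propanoate.
5. Ring order: oxirane (stereocentre), then the dihydropyran ring fused onto the purchased benzene ring; the pyranone ring is made separately; the two halves are joined last.

Assumption: the carbinol carbon of the target is (R) as read from the SMILES, and 1, 4, 8, 9 and all named reagents are purchased.

## Route

Step 1
Reactants: 1 3-methylbut-2-en-1-ol (prenol)
Product: 3 [(2R)-3,3-dimethyloxiran-2-yl]methyl 4-methylbenzenesulfonate, via (R)-3,3-dimethylglycidol 2 (not isolated)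
Conditions: Ti(OiPr)4 (5 mol%), D-(−)-diisopropyl tartrate (6 mol%), t-BuOOH (1.5 equiv), 4 Å MS, CH2Cl2, −20 °C; P(OMe)3 (destroys excess t-BuOOH); then TsCl, Et3N, DMAP (cat.), −10 → 0 °C; recrystallise to upgrade ee
Reagents that add atoms: tert-butyl hydroperoxide, CC(C)(C)OO (epoxide oxygen); 4-methylbenzenesulfonyl chloride, Cc1ccc(cc1)S(=O)(=O)Cl (tosyl group)
Why: Catalytic Sharpless asymmetric epoxidation, in which the titanium/D-(−)-tartrate complex gives the 2R epoxy alcohol (the same facial rule gives 2S with L-(+)-tartrate, as for geraniol), and in situ sulfonylation traps the volatile, water-soluble glycidol 2 without touching the stereocentre.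

Step 2
Reactants: 4 1-(2,4,6-trihydroxyphenyl)ethan-1-one (2.0 equiv); 3 [(2R)-3,3-dimethyloxiran-2-yl]methyl 4-methylbenzenesulfonate (1.0 equiv)
Product: 7 1-[(3R)-3,5,7-trihydroxy-2,2-dimethyl-3,4-dihydro-2H-chromen-6-yl]ethan-1-one, via epoxy iodide 5 (not isolated), via C-alkylated epoxide 6 (not isolated)
Conditions: NaOMe (1.0 equiv), NaI (1.0 equiv), MeOH, 0 → 40 °C; pH 6 buffer wash, crude 6 taken on; then camphorsulfonic acid (10 mol%), CH2Cl2/(CF3)2CHOH (4:1), −20 → 0 °C
Reagents that add atoms: none
Why: Proposed new method: the mono-sodium phenoxide of symmetric 4 reacts in methanol as a vinylogous enolate, so the soft iodide 5 (Finkelstein exchange on 3, direct displacement at CH2) is attacked by ring carbon C3 and the ring re-aromatises by tautomerisation to 6 (closest known reactions: C-methylation and C-prenylation of acylphloroglucinol phenoxides with MeI or prenyl bromide in protic media); acid in a cation-stabilising solvent then opens the trisubstituted epoxide at its tertiary carbon with the unchelated para-OH in a 6-endo sense (closest known reaction: acid-mediated cyclisation of ortho-(2,3-epoxy-3-methylbutyl)phenols to 3-hydroxy-2,2-dimethylchromans; the 2-OH is tied up in the hydrogen bond to the acetyl group), and because the C–O bond at the carbinol carbon is never broken, the (R) centre of 3 becomes C3 of 7 unchanged.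

Step 3
Reactants: 8 methyl 3-oxopentanoate (2.0 equiv); 9 methyl propanoate (1.0 equiv)
Product: 10 methyl 4-methyl-3,5-dioxoheptanoate (racemic at C4)
Conditions: lithium diisopropylamide (4.0 equiv), THF, 0 °C; then 9, 0 °C → rt; aq. HCl quench
Reagents that add atoms: none
Why: Huckin–Weiler γ-acylation (Claisen-type condensation), in which the β-keto ester dianion reacts at its more basic γ-carbon with the ester and the second equivalent of dianion absorbs the proton of the more acidic product; the racemic C4 centre is destroyed in step 4.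

Step 4
Reactants: 10 methyl 4-methyl-3,5-dioxoheptanoate
Product: 11 6-ethyl-4-hydroxy-5-methyl-2H-pyran-2-one
Conditions: DBU (1.0 equiv), toluene, reflux; acidic work-up
Reagents that add atoms: none
Why: Base-mediated lactonisation, in which the enol oxygen of the C5 ketone attacks the methyl ester (6-exo acyl substitution) and loss of methanol followed by enolisation gives the 4-hydroxy-2-pyranone.

Step 5
Reactants: 11 6-ethyl-4-hydroxy-5-methyl-2H-pyran-2-one (1.0 equiv); 7 1-[(3R)-3,5,7-trihydroxy-2,2-dimethyl-3,4-dihydro-2H-chromen-6-yl]ethan-1-one (1.0 equiv)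
Product: 14 3-{[(3R)-6-acetyl-3,5,7-trihydroxy-2,2-dimethyl-3,4-dihydro-2H-chromen-8-yl]methyl}-6-ethyl-4-hydroxy-5-methyl-2H-pyran-2-one, via pyranone Mannich base 12 (not isolated), via methylidene pyrandione 13 (not isolated)
Conditions: 11, Me2N=CH2+ I− (1.05 equiv), MeCN, rt, 1 h; then 7, 50 °C
Reagents that add atoms: N,N-dimethylmethylideneammonium iodide (Eschenmoser's salt), C[N+](C)=C.[I-] (the bridging CH2)
Why: Mannich-type three-component methylenation (carba-Betti coupling), in which the pyranone is aminomethylated at nucleophilic C3 to 12, 12 loses dimethylamine on warming to the quinone-methide-like acceptor 13, and 13 is trapped by the single unsubstituted, doubly oxygen-activated ring carbon C8 of 7; no stereocentre is formed and C3 of the chroman is not involved.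

## Compound list

1 | 3-methylbut-2-en-1-ol (prenol) | CC(C)=CCO | starting material
2 | [(2R)-3,3-dimethyloxiran-2-yl]methanol | CC1(C)O[C@@H]1CO | intermediate
3 | [(2R)-3,3-dimethyloxiran-2-yl]methyl 4-methylbenzenesulfonate | CC1(C)O[C@@H]1COS(=O)(=O)c2ccc(C)cc2 | intermediate
4 | 1-(2,4,6-trihydroxyphenyl)ethan-1-one | CC(=O)c1c(O)cc(O)cc1O | starting material
5 | (2S)-2-(iodomethyl)-3,3-dimethyloxirane (same spatial arrangement as 3; descriptor changes by priority only) | CC1(C)O[C@@H]1CI | intermediate
6 | 1-(3-{[(2R)-3,3-dimethyloxiran-2-yl]methyl}-2,4,6-trihydroxyphenyl)ethan-1-one | CC1(C)O[C@@H]1Cc2c(O)cc(O)c(C(C)=O)c2O | intermediate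
7 | 1-[(3R)-3,5,7-trihydroxy-2,2-dimethyl-3,4-dihydro-2H-chromen-6-yl]ethan-1-one | CC(=O)c1c(O)cc2OC(C)(C)[C@H](O)Cc2c1O | intermediate
8 | methyl 3-oxopentanoate | CCC(=O)CC(=O)OC | starting material
9 | methyl propanoate | CCC(=O)OC | starting material
10 | methyl 4-methyl-3,5-dioxoheptanoate (racemic) | CCC(=O)C(C)C(=O)CC(=O)OC | intermediate
11 | 6-ethyl-4-hydroxy-5-methyl-2H-pyran-2-one | CCc1oc(=O)cc(O)c1C | intermediate
12 | 3-[(dimethylamino)methyl]-6-ethyl-4-hydroxy-5-methyl-2H-pyran-2-one | CCc1oc(=O)c(CN(C)C)c(O)c1C | intermediate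
13 | 6-ethyl-5-methyl-3-methylidene-2H-pyran-2,4(3H)-dione | CCC1=C(C)C(=O)C(=C)C(=O)O1 | intermediate
14 | 3-{[(3R)-6-acetyl-3,5,7-trihydroxy-2,2-dimethyl-3,4-dihydro-2H-chromen-8-yl]methyl}-6-ethyl-4-hydroxy-5-methyl-2H-pyran-2-one | CCc1oc(=O)c(Cc2c(O)c(C(C)=O)c(O)c3c2OC(C)(C)[C@H](O)C3)c(O)c1C | target

## Step count and risks

Total steps: 5. Longest linear sequence: 3 (steps 1 → 2 → 5, or 3 → 4 → 5).

Three steps most likely to fail:

**Step 2 (annulation).** The risks are O-alkylation at the 4-oxygen instead of C-alkylation, double alkylation, base-induced 5-exo closure to a dihydrobenzofuran, and closure through the 2-OH to the 8-acetyl regioisomer, which would have to be separated. The fallback sets the stereocentre by catalytic asymmetric epoxidation of a C-prenyl arene instead of bringing it in with the electrophile. It sets out from 4, which is C-prenylated with prenyl bromide (DBU, THF, 0 °C) to 1-[2,4,6-trihydroxy-3-(3-methylbut-2-en-1-yl)phenyl]ethan-1-one F1. Exhaustive silylation (t-BuMe2SiOTf, 2,6-lutidine, CH2Cl2) gives the tris(tert-butyldimethylsilyl) ether F2. Shi epoxidation (D-fructose-derived Shi ketone 30 mol%, KHSO5 as 2KHSO5·KHSO4·K2SO4, K2CO3 buffer, MeCN/dimethoxymethane, 0 °C) gives the (R)-epoxide F3, the facial sense known for terminal trisubstituted olefins. HF·pyridine in THF then removes the three silyl groups and closes the ring 6-endo under the acidic conditions, and the fallback comes back to the route at 7. This fallback does not remove the 2-OH versus 4-OH question.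

**Step 5 (methylene bridge).** The risks are homodimers (bis-pyranone methane, bis-chroman methane) and retro-Mannich scrambling. The fallback installs the bridge carbon on the arene as an aldehyde and joins the halves reductively. It sets out from 7, which is formylated at its only free ring position (POCl3, DMF, MeCN, 0 °C → rt; aqueous NaOAc, which also cleaves any 3-O-formate) to (3R)-6-acetyl-3,5,7-trihydroxy-2,2-dimethyl-3,4-dihydro-2H-chromene-8-carbaldehyde F4. L-Proline-catalysed Knoevenagel condensation with 11 (CH2Cl2, rt) gives the arylidene pyrandione F5, which is reduced in the same flask by Hantzsch ester (diethyl 2,6-dimethyl-1,4-dihydropyridine-3,5-dicarboxylate), and the fallback comes back to the route at 14.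

**Step 3 (γ-acylation).** The risks are proton transfer from the enolisable ester to the secondary γ-carbanion, low conversion and O-acylation. The fallback replaces the dianion by a neutral Mukaiyama-type acylation of a bis(silyl enol ether). It sets out from 8, which is silylated (Me3SiCl, Et3N) to methyl 3-(trimethylsilyloxy)pent-2-enoate F6 and then (lithium diisopropylamide, Me3SiCl, THF, −78 °C) to 1-methoxy-1,3-bis(trimethylsilyloxy)penta-1,3-diene F7. F7 is acylated at its terminal carbon by propanoyl chloride (Me3SiOTf cat., CH2Cl2, −78 → 20 °C), and aqueous work-up comes back to the route at 10.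

## Further compounds

F1 | step 2 | 1-[2,4,6-trihydroxy-3-(3-methylbut-2-en-1-yl)phenyl]ethan-1-one | CC(=O)c1c(O)cc(O)c(CC=C(C)C)c1O
F2 | step 2 | 1-[2,4,6-tris(tert-butyldimethylsilyloxy)-3-(3-methylbut-2-en-1-yl)phenyl]ethan-1-one | CC(=O)c1c(O[Si](C)(C)C(C)(C)C)cc(O[Si](C)(C)C(C)(C)C)c(CC=C(C)C)c1O[Si](C)(C)C(C)(C)C
F3 | step 2 | 1-(2,4,6-tris(tert-butyldimethylsilyloxy)-3-{[(2R)-3,3-dimethyloxiran-2-yl]methyl}phenyl)ethan-1-one | CC1(C)O[C@@H]1Cc2c(O[Si](C)(C)C(C)(C)C)cc(O[Si](C)(C)C(C)(C)C)c(C(C)=O)c2O[Si](C)(C)C(C)(C)C
F4 | step 5 | (3R)-6-acetyl-3,5,7-trihydroxy-2,2-dimethyl-3,4-dihydro-2H-chromene-8-carbaldehyde | CC(=O)c1c(O)c(C=O)c2OC(C)(C)[C@H](O)Cc2c1O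
F5 | step 5 | 3-{[(3R)-6-acetyl-3,5,7-trihydroxy-2,2-dimethyl-3,4-dihydro-2H-chromen-8-yl]methylidene}-6-ethyl-5-methyl-2H-pyran-2,4(3H)-dione | CCC1=C(C)C(=O)C(=Cc2c(O)c(C(C)=O)c(O)c3c2OC(C)(C)[C@H](O)C3)C(=O)O1
F6 | step 3 | methyl 3-(trimethylsilyloxy)pent-2-enoate | CCC(O[Si](C)(C)C)=CC(=O)OC
F7 | step 3 | 1-methoxy-1,3-bis(trimethylsilyloxy)penta-1,3-diene | CC=C(O[Si](C)(C)C)C=C(OC)O[Si](C)(C)C
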